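Everything rests on making the aryl ether bond C8a–O1 last. The feature exploited is that the ring C oxygen O1 sits between the aromatic carbon C8a of ring A and the phenyl-bearing stereocentre C2, so the carbinol oxygen of a preformed (S)-alcohol can become O1 while all bonds at C2 stay intact. A single palladium-catalysed intramolecular etherification of a C8a bromide thus forges C8a–O1, closes six-membered ring C and transfers the configuration. The precursor is a hexasubstituted bromoarene (MOM ethers at C5 and C7, MOM-protected pyrone at C6, prenyl at C8) with a three-carbon chain on C4a: C4 a silyl-protected carbinol of either configuration, C2 the free (S)-alcohol. Later oxidation at C4 merges the epimers.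

Key step: step 15

Assumption: the target carries no descriptor for the aryl–pyrone axis, so rotamers or atropisomers about it, like the C4 epimers, are carried as mixtures that converge at the ketone stage.

Design notes: (a) The C4 hydroxyl goes through the key step as a TBS ether. A free C4 alkoxide would bind the arylpalladium centre in a five-membered chelate and could reduce the C8a–Br bond by β-hydride elimination. (b) C6 is functionalised as an iodide. It blocks C6 during the Claisen shift and lets the pyrone be coupled while the C8a bromide stays untouched.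

Abbreviations: flavanone numbering is used for ring A positions. Pyr = 6-ethyl-4-(methoxymethoxy)-5-methyl-2-oxo-2H-pyran-3-yl. Ar = 2-bromo-4,6-bis(methoxymethoxy)-3-(3-methylbut-2-en-1-yl)-5-Pyr-phenyl.

**Fragment 1 (pyrone)**

Step 1
Reactants: 1 3-pentanone
Product: 2 3-(trimethylsilyloxy)pent-2-ene (E/Z mixture)
Conditions: TMSOTf, Et3N, CH2Cl2, 0 °C
Reagents that add atoms: trimethylsilyl triflate C[Si](C)(C)OS(=O)(=O)C(F)(F)F
Why: Soft enolisation (enol silane formation) of a symmetrical ketone can give only one regioisomer, and both alkene geometries lead to the same pyrone.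

Step 2
Reactants: 2 3-(trimethylsilyloxy)pent-2-ene; 3 malonyl dichloride
Product: 5 6-ethyl-4-hydroxy-5-methyl-2H-pyran-2-one, via acyl chloride 4 (not isolated)
Conditions: Et2O, −78 °C → rt
Reagents that add atoms: none
Why: In this enol silane/malonyl dichloride pyrone annulation, C-acylation by one acid chloride and O-acylation of the resulting enol by the other build the 4-hydroxy-2-pyrone, with ethyl at C6 and methyl at C5 fixed by the ketone skeleton.

Step 3
Reactants: 5 6-ethyl-4-hydroxy-5-methyl-2H-pyran-2-one
Product: 6 6-ethyl-4-hydroxy-3-iodo-5-methyl-2H-pyran-2-one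
Conditions: NIS, MeCN, rt
Reagents that add atoms: N-iodosuccinimide O=C1CCC(=O)N1I
Why: Electrophilic iodination of the vinylogous acid can occur only at pyrone C3, the one unsubstituted and most nucleophilic ring carbon.

Step 4
Reactants: 6 6-ethyl-4-hydroxy-3-iodo-5-methyl-2H-pyran-2-one
Product: 7 6-ethyl-3-iodo-4-(methoxymethoxy)-5-methyl-2H-pyran-2-one
Conditions: MOMCl, iPr2NEt, CH2Cl2, 0 °C → rt
Reagents that add atoms: chloromethyl methyl ether COCCl
Why: O-alkylation (MOM ether formation) masks the acidic pyrone hydroxyl for the organometallic and basic steps, and the group falls together with the aryl MOM ethers at the end.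

**Fragment 2 (ring A)**

Step 5
Reactants: 8 5-bromoresorcinol
Product: 10 2-bromo-4,6-dihydroxybenzaldehyde, via iminium chloride 9 (not isolated)
Conditions: POCl3, DMF, 0 °C → rt; then ice–water
Reagents that add atoms: N,N-dimethylformamide CN(C)C=O; water O
Why: Vilsmeier–Haack formylation attacks the carbon para to one hydroxyl and ortho to the other, as with orcinol, which places the future C4 carbon next to the bromine-bearing future C8a.

Step 6
Reactants: 10 2-bromo-4,6-dihydroxybenzaldehyde
Product: 11 6-bromo-2,4-dihydroxy-3-iodobenzaldehyde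
Conditions: I2, HIO3, EtOH–H2O, rt
Reagents that add atoms: iodine II; iodic acid OI(=O)=O
Why: Electrophilic aromatic iodination of chelated 2,4-dihydroxyaryl carbonyl compounds under these conditions favours the carbon between the two hydroxyls (future C6), and here the only other free site is also crowded by bromine.

Step 7
Reactants: 11 6-bromo-2,4-dihydroxy-3-iodobenzaldehyde; 12 3-chloro-3-methylbut-1-yne
Product: 13 6-bromo-2-hydroxy-3-iodo-4-[(2-methylbut-3-yn-2-yl)oxy]benzaldehyde
Conditions: DBU, CuCl2·2H2O (1 mol %), MeCN, 0 °C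
Reagents that add atoms: none
Why: Copper-catalysed propargylic etherification alkylates only the more acidic, non-chelated hydroxyl para to the aldehyde (future C7–OH), because the C5 hydroxyl is held in a hydrogen bond to the formyl group.

Step 8
Reactants: 13 6-bromo-2-hydroxy-3-iodo-4-[(2-methylbut-3-yn-2-yl)oxy]benzaldehyde
Product: 14 6-bromo-2-hydroxy-3-iodo-4-[(2-methylbut-3-en-2-yl)oxy]benzaldehyde
Conditions: H2 (1 atm, one equivalent taken up), Pd/CaCO3 poisoned with Pb(OAc)2, quinoline, EtOAc, rt
Reagents that add atoms: none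
Why: Lindlar semihydrogenation stops at the terminal alkene and, with quinoline and controlled hydrogen uptake, should leave both aryl halides and the aldehyde alone.

Step 9
Reactants: 14 6-bromo-2-hydroxy-3-iodo-4-[(2-methylbut-3-en-2-yl)oxy]benzaldehyde
Product: 16 2-bromo-4,6-dihydroxy-5-iodo-3-(3-methylbut-2-en-1-yl)benzaldehyde, via cyclohexadienone 15 (not isolated)
Conditions: toluene, 110 °C (sealed tube)
Reagents that add atoms: none
Why: In this aromatic Claisen rearrangement the C6 ortho position is blocked by iodine, so the [3,3] shift can end productively only at C8, turning the 1,1-dimethylallyl group into prenyl before the dienone tautomerises.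

Step 10
Reactants: 16 2-bromo-4,6-dihydroxy-5-iodo-3-(3-methylbut-2-en-1-yl)benzaldehyde
Product: 17 2-bromo-5-iodo-4,6-bis(methoxymethoxy)-3-(3-methylbut-2-en-1-yl)benzaldehyde
Conditions: NaH, MOMCl, DMF, 0 °C → rt
Reagents that add atoms: chloromethyl methyl ether COCCl
Why: Williamson-type alkylation of the bis-phenoxide protects both hindered phenols in one operation, and the non-enolisable aldehyde tolerates NaH.

**Union and elaboration**

Step 11
Reactants: 7 6-ethyl-3-iodo-4-(methoxymethoxy)-5-methyl-2H-pyran-2-one; 17 2-bromo-5-iodo-4,6-bis(methoxymethoxy)-3-(3-methylbut-2-en-1-yl)benzaldehyde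
Product: 20 Ar–CHO (2-bromo-4,6-bis(methoxymethoxy)-3-(3-methylbut-2-en-1-yl)-5-Pyr-benzaldehyde), via pyronylmagnesium chloride 18 (not isolated), via pyronylzinc chloride 19 (not isolated)
Conditions: 7, iPrMgCl·LiCl, THF, −40 °C; ZnCl2, −40 °C → rt; then 17, Pd2(dba)3 (2.5 mol %), SPhos (10 mol %), THF, 50 °C
Reagents that add atoms: none
Why: In this Negishi coupling, halogen–magnesium exchange on the α-iodo-β-alkoxy enoate motif (known for 5-iodo-1,3-dioxin-4-ones) and transmetalation give an aldehyde-tolerant zinc reagent, and zerovalent palladium inserts into the carbon–iodine bond at C6 much faster than into the doubly flanked C8a–Br bond.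

Step 12
Reactants: 20 Ar–CHO; 21 acetophenone
Product: 24 rac-3-Ar-3-hydroxy-1-phenylpropan-1-one, via lithium enolate 22 (not isolated), via lithium aldolate 23 (not isolated)
Conditions: 21, LiN(iPr)2, THF, −78 °C; then 20, −78 °C; AcOH quench at −78 °C
Reagents that add atoms: none
Why: Aldol addition of a preformed lithium enolate to a non-enolisable aldehyde is fast at −78 °C, a cold acidic quench prevents retro-aldol, and the new C4 centre is deliberately left racemic because step 17 destroys it.

Step 13
Reactants: 24 rac-3-Ar-3-hydroxy-1-phenylpropan-1-one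
Product: 25 rac-3-Ar-3-[(tert-butyldimethylsilyl)oxy]-1-phenylpropan-1-one
Conditions: TBSOTf, 2,6-lutidine, CH2Cl2, −78 → 0 °C
Reagents that add atoms: tert-butyldimethylsilyl triflate CC(C)(C)[Si](C)(C)OS(=O)(=O)C(F)(F)F
Why: Silyl ether formation removes the one hydroxyl that could later chelate palladium and deliver hydride to it, stops retro-aldol and dehydration of the aldol, and uses a group bulky enough to resist oxygen-to-oxygen migration.

Step 14
Reactants: 25 rac-3-Ar-3-[(tert-butyldimethylsilyl)oxy]-1-phenylpropan-1-one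
Product: 26 (1S)-3-Ar-3-[(tert-butyldimethylsilyl)oxy]-1-phenylpropan-1-ol (both epimers at the silyloxy carbon, future C4)
Conditions: RuCl(p-cymene)[(S,S)-TsDPEN] (2 mol %), HCO2H–Et3N (1:1), EtOAc, 35 °C
Reagents that add atoms: none
Why: In Noyori–Ikariya asymmetric transfer hydrogenation the (S,S)-catalyst reduces aryl alkyl ketones in the sense that gives (S)-1-phenylethanol from acetophenone, and since phenyl outranks the CH2 chain here too, the future C2 carbinol is set as (S) under catalyst control in both C4 epimers.

Step 15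
Reactants: 26 (1S)-3-Ar-3-[(tert-butyldimethylsilyl)oxy]-1-phenylpropan-1-ol
Product: 27 (2S)-4-[(tert-butyldimethylsilyl)oxy]-5,7-bis(methoxymethoxy)-8-(3-methylbut-2-en-1-yl)-2-phenyl-6-Pyr-chroman (both C4 epimers)
Conditions: Pd2(dba)3 (5 mol %), RockPhos [2-(di-tert-butylphosphino)-3-methoxy-6-methyl-2′,4′,6′-triisopropylbiphenyl] (12 mol %), Cs2CO3, toluene, 90 °C
Reagents that add atoms: none
Why: Zerovalent palladium carrying the bulky biarylphosphine adds oxidatively to C8a–Br, carbonate deprotonates the coordinated C2 hydroxyl, and C–O reductive elimination from the divalent arylpalladium alkoxide releases the chroman. The closest known reaction type is the Buchwald–Hartwig-type intramolecular etherification of aryl bromides with secondary alcohols, which is known to give chromans from enantioenriched alcohols with the configuration preserved. Six-membered ring C closes by reductive elimination from a seven-membered oxapalladacycle, formally a 6-exo closure at the sp2 carbon C8a with bromide departing outside the ring. No stereocentre is created, because only the O–H and C8a–Br bonds are broken, so C2 stays (S), and unequal rates of the two C4 epimers have no consequence. The step needs reductive elimination to outrun β-hydride elimination of the C2 alkoxide and needs a single oxygen nucleophile, which the di-tert-butyl biaryl ligand and the full protection of every other oxygen (TBS at C4, three MOM groups) respectively secure. The C8 prenyl alkene could insert only through a strained four-membered or 5-endo pathway, so Heck-type diversion is not expected.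

Step 16
Reactants: 27 (2S)-4-silyloxy chroman
Product: 28 (2S)-5,7-bis(methoxymethoxy)-8-(3-methylbut-2-en-1-yl)-2-phenyl-6-Pyr-chroman-4-ol (both C4 epimers)
Conditions: Bu4NF, AcOH, THF, rt → 40 °C
Reagents that add atoms: none
Why: Fluoride-mediated desilylation, buffered with acetic acid to spare the pyrone, frees the C4 carbinol while the MOM ethers, the aryl ether and the prenyl group are inert.

Step 17
Reactants: 28 (2S)-flavan-4-ol
Product: 29 (2S)-5,7-bis(methoxymethoxy)-8-(3-methylbut-2-en-1-yl)-2-phenyl-6-Pyr-chroman-4-one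
Conditions: Dess–Martin periodinane, NaHCO3, CH2Cl2, 0 °C → rt
Reagents that add atoms: none
Why: Dess–Martin oxidation turns both C4 epimers into one ketone under buffered, non-basic conditions that neither touch the prenyl alkene nor open ring C, so C2 is not at risk.

Step 18
Reactants: 29 (2S)-tris-MOM flavanone
Product: 30 (2S)-6-(6-ethyl-4-hydroxy-5-methyl-2-oxo-2H-pyran-3-yl)-5,7-dihydroxy-8-(3-methylbut-2-en-1-yl)-2-phenylchroman-4-one (CNP0482269.1)
Conditions: HCl (3 M aq), MeOH, rt
Reagents that add atoms: none
Why: Acid-catalysed acetal exchange with methanol removes the three MOM groups at once under the mild conditions customary for prenylated flavanones, kept cool and short so that the prenyl group does not add to the C7 hydroxyl and ring C does not open at C2.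

**Compound list**

1 | 3-pentanone | CCC(=O)CC | starting material
2 | 3-(trimethylsilyloxy)pent-2-ene (E/Z mixture) | CC=C(CC)O[Si](C)(C)C | intermediate
3 | malonyl dichloride | O=C(Cl)CC(=O)Cl | starting material
4 | 4-methyl-3,5-dioxoheptanoyl chloride | CCC(=O)C(C)C(=O)CC(=O)Cl | intermediate (not isolated)
5 | 6-ethyl-4-hydroxy-5-methyl-2H-pyran-2-one | CCc1oc(=O)cc(O)c1C | intermediate
6 | 6-ethyl-4-hydroxy-3-iodo-5-methyl-2H-pyran-2-one | CCc1oc(=O)c(I)c(O)c1C | intermediate
7 | 6-ethyl-3-iodo-4-(methoxymethoxy)-5-methyl-2H-pyran-2-one | CCc1oc(=O)c(I)c(OCOC)c1C | intermediate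
8 | 5-bromoresorcinol | Oc1cc(O)cc(Br)c1 | starting material
9 | [(2-bromo-4,6-dihydroxyphenyl)methylidene]dimethylammonium chloride | C[N+](C)=Cc1c(O)cc(O)cc1Br.[Cl-] | intermediate (not isolated)
10 | 2-bromo-4,6-dihydroxybenzaldehyde | O=Cc1c(O)cc(O)cc1Br | intermediate
11 | 6-bromo-2,4-dihydroxy-3-iodobenzaldehyde | O=Cc1c(O)c(I)c(O)cc1Br | intermediate
12 | 3-chloro-3-methylbut-1-yne | C#CC(C)(C)Cl | starting material
13 | 6-bromo-2-hydroxy-3-iodo-4-[(2-methylbut-3-yn-2-yl)oxy]benzaldehyde | O=Cc1c(O)c(I)c(OC(C)(C)C#C)cc1Br | intermediate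
14 | 6-bromo-2-hydroxy-3-iodo-4-[(2-methylbut-3-en-2-yl)oxy]benzaldehyde | O=Cc1c(O)c(I)c(OC(C)(C)C=C)cc1Br | intermediate
15 | 2-bromo-6-hydroxy-5-iodo-3-(3-methylbut-2-en-1-yl)-4-oxocyclohexa-1,5-diene-1-carbaldehyde (racemic) | O=CC1=C(Br)C(CC=C(C)C)C(=O)C(I)=C1O | intermediate (not isolated)
16 | 2-bromo-4,6-dihydroxy-5-iodo-3-(3-methylbut-2-en-1-yl)benzaldehyde | O=Cc1c(O)c(I)c(O)c(CC=C(C)C)c1Br | intermediate
17 | 2-bromo-5-iodo-4,6-bis(methoxymethoxy)-3-(3-methylbut-2-en-1-yl)benzaldehyde | O=Cc1c(OCOC)c(I)c(OCOC)c(CC=C(C)C)c1Br | intermediate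
18 | [6-ethyl-4-(methoxymethoxy)-5-methyl-2-oxo-2H-pyran-3-yl]magnesium chloride | CCc1oc(=O)c([Mg]Cl)c(OCOC)c1C | intermediate (not isolated)
19 | [6-ethyl-4-(methoxymethoxy)-5-methyl-2-oxo-2H-pyran-3-yl]zinc chloride | CCc1oc(=O)c([Zn]Cl)c(OCOC)c1C | intermediate (not isolated)
20 | 2-bromo-5-[6-ethyl-4-(methoxymethoxy)-5-methyl-2-oxo-2H-pyran-3-yl]-4,6-bis(methoxymethoxy)-3-(3-methylbut-2-en-1-yl)benzaldehyde | CCc1oc(=O)c(-c2c(OCOC)c(CC=C(C)C)c(Br)c(C=O)c2OCOC)c(OCOC)c1C | intermediate
21 | acetophenone | CC(=O)c1ccccc1 | starting material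
22 | lithium 1-phenylethenolate | [Li]OC(=C)c1ccccc1 | intermediate (not isolated)
23 | lithium alkoxide of 24 (racemic) | CCc1oc(=O)c(-c2c(OCOC)c(CC=C(C)C)c(Br)c(c2OCOC)C(CC(=O)c2ccccc2)O[Li])c(OCOC)c1C | intermediate (not isolated)
24 | rac-3-Ar-3-hydroxy-1-phenylpropan-1-one | CCc1oc(=O)c(-c2c(OCOC)c(CC=C(C)C)c(Br)c(c2OCOC)C(O)CC(=O)c2ccccc2)c(OCOC)c1C | intermediate
25 | rac-3-Ar-3-[(tert-butyldimethylsilyl)oxy]-1-phenylpropan-1-one | CCc1oc(=O)c(-c2c(OCOC)c(CC=C(C)C)c(Br)c(c2OCOC)C(CC(=O)c2ccccc2)O[Si](C)(C)C(C)(C)C)c(OCOC)c1C | intermediate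
26 | (1S)-3-Ar-3-[(tert-butyldimethylsilyl)oxy]-1-phenylpropan-1-ol, both epimers at the silyloxy carbon (key-step precursor) | CCc1oc(=O)c(-c2c(OCOC)c(CC=C(C)C)c(Br)c(c2OCOC)C(C[C@H](O)c2ccccc2)O[Si](C)(C)C(C)(C)C)c(OCOC)c1C | intermediate
27 | (2S)-4-[(tert-butyldimethylsilyl)oxy]-5,7-bis(methoxymethoxy)-8-prenyl-2-phenyl-6-Pyr-chroman, both C4 epimers (key-step product) | CCc1oc(=O)c(-c2c(OCOC)c(CC=C(C)C)c3c(c2OCOC)C(O[Si](C)(C)C(C)(C)C)C[C@@H](c2ccccc2)O3)c(OCOC)c1C | intermediate
28 | (2S)-5,7-bis(methoxymethoxy)-8-prenyl-2-phenyl-6-Pyr-chroman-4-ol, both C4 epimers | CCc1oc(=O)c(-c2c(OCOC)c(CC=C(C)C)c3c(c2OCOC)C(O)C[C@@H](c2ccccc2)O3)c(OCOC)c1C | intermediate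
29 | (2S)-5,7-bis(methoxymethoxy)-8-prenyl-2-phenyl-6-Pyr-chroman-4-one | CCc1oc(=O)c(-c2c(OCOC)c(CC=C(C)C)c3c(c2OCOC)C(=O)C[C@@H](c2ccccc2)O3)c(OCOC)c1C | intermediate
30 | (2S)-6-(6-ethyl-4-hydroxy-5-methyl-2-oxo-2H-pyran-3-yl)-5,7-dihydroxy-8-(3-methylbut-2-en-1-yl)-2-phenylchroman-4-one | CCc1oc(=O)c(-c2c(O)c(CC=C(C)C)c3c(c2O)C(=O)C[C@@H](c2ccccc2)O3)c(O)c1C | target

Total step count: 18. Longest linear sequence: 14 (steps 5–18, from 5-bromoresorcinol 8). The pyrone branch (steps 1–4) joins at step 11.

**Steps most likely to fail**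

1. **Step 15.**
   - What may go wrong: Oxidative addition may be slow at a bromide flanked by two ortho substituents on an electron-rich ring. β-Hydride elimination from the palladium alkoxide may outrun C–O reductive elimination, causing hydrodebromination. Base may also move the silyl group from the C4 oxygen to the C2 oxygen.
   - Fallback: it forms O1–C2 instead of C8a–O1, sets out from 25 and comes back at 27. Ketone 25 would be reduced with RuCl(p-cymene)[(R,R)-TsDPEN] and HCO2H–Et3N to the (1R)-alcohol F1. Miyaura borylation (PdCl2(dppf), B2pin2, KOAc, dioxane, 90 °C) would give the C8a pinacol boronate F2. Oxidation with NaBO3·4H2O in THF–H2O would then give the C8a phenol F3. Mitsunobu cyclisation (PPh3, DIAD, THF, 0 °C) would displace the activated benzylic oxygen with inversion and deliver 27 with the (2S) configuration.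

2. **Step 11.**
   - What may go wrong: Transmetalation and reductive elimination may be sluggish at a biaryl-type bond with four ortho substituents. The metalated pyrone may decompose before it couples. Late insertion into the C8a–Br bond may occur once the iodide is consumed.
   - Fallback: it reverses the polarity, sets out from 17 and comes back at 20. Miyaura borylation selective for the carbon–iodine bond (PdCl2(dppf), B2pin2, KOAc, dioxane, 80 °C) would give the aryl pinacol boronate F4. This would be joined to iodopyrone 7 by Suzuki–Miyaura coupling (Pd(OAc)2, SPhos, K3PO4, toluene–H2O, 60 °C) to give 20.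

3. **Step 6.**
   - What may go wrong: Site selectivity between the two free ring positions may be poor, or the ring may be iodinated twice.
   - Fallback: it reverses the order of events so that symmetry settles both regiochemical questions, sets out from 8, replaces steps 5 and 6 and comes back at 11. Iodination of 8 with I2 and NaHCO3 in water at 0 °C would give 5-bromo-2-iodoresorcinol F5. Its two remaining ring positions are equivalent. Casnati–Skattebøl ortho-formylation (MgCl2, Et3N, paraformaldehyde, MeCN, reflux) under non-acidic conditions, which should not loosen the iodide, would then lead to 11.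

**Further compounds**

F1 | step 15 | (1R)-3-Ar-3-[(tert-butyldimethylsilyl)oxy]-1-phenylpropan-1-ol, both epimers at the silyloxy carbon | CCc1oc(=O)c(-c2c(OCOC)c(CC=C(C)C)c(Br)c(c2OCOC)C(C[C@@H](O)c2ccccc2)O[Si](C)(C)C(C)(C)C)c(OCOC)c1C
F2 | step 15 | C8a pinacol boronate of F1 (Bpin in place of Br) | CCc1oc(=O)c(-c2c(OCOC)c(CC=C(C)C)c(B3OC(C)(C)C(C)(C)O3)c(c2OCOC)C(C[C@@H](O)c2ccccc2)O[Si](C)(C)C(C)(C)C)c(OCOC)c1C
F3 | step 15 | C8a phenol of F1 (OH in place of Br) | CCc1oc(=O)c(-c2c(OCOC)c(CC=C(C)C)c(O)c(c2OCOC)C(C[C@@H](O)c2ccccc2)O[Si](C)(C)C(C)(C)C)c(OCOC)c1C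
F4 | step 11 | 2-bromo-4,6-bis(methoxymethoxy)-3-(3-methylbut-2-en-1-yl)-5-(4,4,5,5-tetramethyl-1,3,2-dioxaborolan-2-yl)benzaldehyde | O=Cc1c(OCOC)c(B2OC(C)(C)C(C)(C)O2)c(OCOC)c(CC=C(C)C)c1Br
F5 | step 6 | 5-bromo-2-iodoresorcinol | Oc1cc(Br)cc(O)c1I
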